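The 3,6-dihydro-1,2-dioxine (O1, O2, C3–C6) is disconnected at both peroxide C–O bonds. Its four carbons, with tertiary oxygenated C6 and the cis C4=C5 alkene, become a 1-hexadecylcyclobut-2-en-1-ol once a C3–C6 bond is drawn; that strained bond is the feature exploited. One cobalt-catalysed aerobic operation turns the alcohol into its alkoxy radical, cleaves C3–C6 and inserts dioxygen, forming C3–O2 and O1–C6 and the ring. The precursor is the cyclobutenol bearing the CH2CO2Me arm on C3, built with hydroxyl trans to the arm so that it cannot lactonise. Ketalisation, separation of the C6 epimers and resolution complete the target.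

Key step: step 6

Remark: every compound before step 9 is racemic and its SMILES shows one enantiomer; the target SMILES is read as (3S,6R), methoxy trans to the ester arm.

Step 1
Reactants: 1 cyclobutanone; 2 methyl bromoacetate
Product: 5 methyl 2-(2-oxocyclobutyl)acetate (racemic), via cyclohexylimine 3 (not isolated), via alkylated imine 4 (not isolated)
Conditions: c-C6H11NH2, 4 Å MS, Et2O, 25 °C; LiN(i-Pr)2 (LDA), THF, −78 °C; 2, −78 → 0 °C; aq. oxalic acid, 25 °C
Reagents that add atoms: water, O
Why: Metalloenamine (azaenolate) alkylation: the lithiated N-cyclohexylimine is C-alkylated by the reactive α-bromo ester without the self-aldol condensation that the free cyclobutanone enolate suffers, and mild acid hydrolysis returns the ketone, the new α-stereocentre being formed as a racemate.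

Step 2
Reactants: 5 methyl 2-(2-oxocyclobutyl)acetate
Product: 6 methyl 2-[2-(trifluoromethanesulfonyloxy)cyclobut-2-en-1-yl]acetate (racemic)
Conditions: LDA, THF, −78 °C; PhNTf2, −78 → 0 °C
Reagents that add atoms: N-phenylbis(trifluoromethanesulfonimide), O=S(=O)(N(c1ccccc1)S(=O)(=O)C(F)(F)F)C(F)(F)F
Why: Kinetic enolate O-sulfonylation (enol triflate formation): LDA at −78 °C removes a proton from the unhindered α′-methylene and not from the substituted α-carbon or the less acidic ester methylene, and the lithium enolate is trapped on oxygen by the triflimide, the existing stereocentre being untouched.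

Step 3
Reactants: 6 methyl 2-[2-(trifluoromethanesulfonyloxy)cyclobut-2-en-1-yl]acetate; 7 1-bromohexadecane
Product: 9 methyl 2-(2-hexadecylcyclobut-2-en-1-yl)acetate (racemic), via hexadecylmagnesium bromide 8 (not isolated)
Conditions: 7, Mg, THF, 40 °C; then 6, Fe(acac)3 (5 mol %), THF/NMP, −30 °C
Reagents that add atoms: none
Why: Iron-catalysed Kumada-type alkyl–alkenyl cross-coupling: the low-valent iron species activates the C–OTf bond within minutes at −30 °C, faster than the Grignard reagent attacks the methyl ester, and no stereocentre is made or touched.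

Step 4
Reactants: 9 methyl 2-(2-hexadecylcyclobut-2-en-1-yl)acetate
Product: 10 methyl 2-(1-hexadecyl-5-oxabicyclo[2.1.0]pentan-2-yl)acetate (racemic, epoxide oxygen trans to the acetate arm)
Conditions: mCPBA, NaHCO3, CH2Cl2, 0 °C
Reagents that add atoms: 3-chloroperoxybenzoic acid, O=C(OO)c1cccc(Cl)c1
Why: Prilezhaev epoxidation of the electron-rich trisubstituted cyclobutene: the peracid should approach the flat four-membered ring from the face opposite the CH2CO2Me arm on the adjacent sp3 carbon, which sets both epoxide carbons with oxygen trans to the arm, while the bicarbonate buffer suppresses acid-induced ring contraction of the strained epoxide.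

Step 5
Reactants: 10 methyl 2-(1-hexadecyl-5-oxabicyclo[2.1.0]pentan-2-yl)acetate
Product: 12 methyl 2-[(1R*,4R*)-4-hexadecyl-4-hydroxycyclobut-2-en-1-yl]acetate (racemic, hydroxyl trans to the arm), via hydroxy selenide 11 (not isolated)
Conditions: PhSeSePh, NaBH4, MeOH, 0 → 25 °C; 30% H2O2, pyridine, THF, 0 → 20 °C
Reagents that add atoms: none
Why: Selenolate epoxide opening followed by selenoxide syn-elimination: the soft selenolate attacks the secondary epoxide carbon by SN2 with inversion, so the tertiary C–O bond and the trans hydroxyl/arm relationship from step 4 are kept, and the selenoxide can eliminate only away from the quaternary carbinol to give the cyclobut-2-en-1-ol, whose hydroxyl cannot reach the ester to lactonise.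

Step 6
Reactants: 12 methyl 2-[(1R*,4R*)-4-hexadecyl-4-hydroxycyclobut-2-en-1-yl]acetate
Product: 14 methyl 2-(6-hexadecyl-6-hydroxy-3,6-dihydro-1,2-dioxin-3-yl)acetate (racemic at C3, C6 epimers in equilibrium), via hydroperoxy enone 13 (not isolated)
Conditions: Co(acac)2 (20 mol %), O2 (1 atm), MeCN, 20 °C, dark
Reagents that add atoms: dioxygen, O=O
Why: Proposed new method: divalent cobalt and dioxygen should convert 12 into a trivalent cobalt alkoxide whose homolysis, driven by relief of cyclobutene strain, cleaves the C3–C6 bond (cleavage of C5–C6 would give a vinyl radical) and leaves a cis-configured 1-acylallyl radical; dioxygen adds at C3, the terminus that keeps the enone conjugated, and the cobalt cycle reduces the peroxyl radical to hydroperoxide 13. The closest known reaction type is the Co(acac)2- or Mn(acac)3-catalysed aerobic ring expansion of cyclobutanols and cyclopropanols to 1,2-dioxan-3-ols and 1,2-dioxolan-3-ols, which has not been shown for a cyclobutenol with retention of the ring alkene. The dioxine ring closes by 6-exo-trig addition of the hydroperoxide oxygen to the C6 ketone, which is possible only because the four-membered ring delivers the C4=C5 bond cis. C3 arises from a planar radical and is racemic, and C6 is a freely equilibrating hemiketal centre, so no stereocontrol is asked of this step. The selectivity needed is regiochemical (bond cleaved, site of dioxygen capture) and geometric (retention of the cis alkene), secured by ring strain and allylic stabilisation in the substrate and by fast radical capture under a dioxygen atmosphere at ambient temperature.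

Step 7
Reactants: 14 methyl 2-(6-hexadecyl-6-hydroxy-3,6-dihydro-1,2-dioxin-3-yl)acetate
Product: 15 methyl 2-(6-hexadecyl-6-methoxy-3,6-dihydro-1,2-dioxin-3-yl)acetate (racemic, pair of C6 epimers)
Conditions: MeOH, p-TsOH·H2O (cat.), 20 °C
Reagents that add atoms: methanol, CO
Why: Acid-catalysed acetal exchange through the peroxide-stabilised oxocarbenium ion at C6: methanol as solvent drives the hemiketal to the methyl ketal, C3 is untouched, and because neither face of the cation is strongly favoured both C6 epimers should form, so the product is carried on as the epimer pair.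

Step 8
Reactants: 15 methyl 2-(6-hexadecyl-6-methoxy-3,6-dihydro-1,2-dioxin-3-yl)acetate
Product: 16 methyl 2-[(3S*,6R*)-6-hexadecyl-6-methoxy-3,6-dihydro-1,2-dioxin-3-yl]acetate (racemic, methoxy trans to the arm)
Conditions: SiO2 flash chromatography, hexane/EtOAc gradient, 20 °C
Reagents that add atoms: none
Why: Diastereomer separation by adsorption chromatography on silica gel: the two C6 epimers in 15 are diastereomers of different polarity, no bond is made or broken, the trans-methoxy racemate 16 is to be assigned by NOE contacts of H-3 with the methoxy group, and the cis-methoxy racemate removed here can be re-equilibrated to 15 under the conditions of step 7.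

Step 9
Reactants: 16 methyl 2-[(3S*,6R*)-6-hexadecyl-6-methoxy-3,6-dihydro-1,2-dioxin-3-yl]acetate
Product: 17 methyl 2-[(3S,6R)-6-hexadecyl-6-methoxy-3,6-dihydro-1,2-dioxin-3-yl]acetate
Conditions: preparative HPLC, amylose tris(3,5-dimethylphenylcarbamate) stationary phase, hexane/i-PrOH, 25 °C
Reagents that add atoms: none
Why: Resolution by chromatography on a chiral stationary phase: no bond is made or broken, the two enantiomers of 16 are separated through diastereomeric adsorption complexes, and the (3S,6R) fraction is to be assigned by comparing its electronic circular dichroism with the calculated spectrum.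

Compound list
1 | cyclobutanone | O=C1CCC1 | starting material
2 | methyl bromoacetate | COC(=O)CBr | starting material
3 | N-cyclohexylcyclobutanimine | C1CCC(CC1)N=C1CCC1 | intermediate (not isolated)
4 | methyl 2-[2-(cyclohexylimino)cyclobutyl]acetate, racemic | COC(=O)C[C@@H]1CCC1=NC1CCCCC1 | intermediate (not isolated)
5 | methyl 2-(2-oxocyclobutyl)acetate, racemic | COC(=O)C[C@@H]1CCC1=O | intermediate
6 | methyl 2-[2-(trifluoromethanesulfonyloxy)cyclobut-2-en-1-yl]acetate, racemic | COC(=O)C[C@@H]1CC=C1OS(=O)(=O)C(F)(F)F | intermediate
7 | 1-bromohexadecane | CCCCCCCCCCCCCCCCBr | starting material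
8 | hexadecylmagnesium bromide | CCCCCCCCCCCCCCCC[Mg]Br | intermediate (not isolated)
9 | methyl 2-(2-hexadecylcyclobut-2-en-1-yl)acetate, racemic | COC(=O)C[C@@H]1CC=C1CCCCCCCCCCCCCCCC | intermediate
10 | methyl 2-(1-hexadecyl-5-oxabicyclo[2.1.0]pentan-2-yl)acetate, racemic, epoxide oxygen trans to the acetate arm | COC(=O)C[C@@H]1C[C@H]2O[C@@]12CCCCCCCCCCCCCCCC | intermediate
11 | methyl 2-[2-hexadecyl-2-hydroxy-3-(phenylselanyl)cyclobutyl]acetate, racemic, hydroxyl trans to both the arm and the selanyl group | COC(=O)C[C@@H]1C[C@H]([Se]c2ccccc2)[C@]1(O)CCCCCCCCCCCCCCCC | intermediate (not isolated)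
12 | methyl 2-[(1R*,4R*)-4-hexadecyl-4-hydroxycyclobut-2-en-1-yl]acetate, racemic, hydroxyl trans to the arm | CCCCCCCCCCCCCCCC[C@@]1(O)C=C[C@H]1CC(=O)OC | intermediate
13 | methyl (4Z)-3-hydroperoxy-6-oxodocos-4-enoate, racemic | CCCCCCCCCCCCCCCCC(=O)/C=C\[C@H](CC(=O)OC)OO | intermediate (not isolated)
14 | methyl 2-(6-hexadecyl-6-hydroxy-3,6-dihydro-1,2-dioxin-3-yl)acetate, racemic at C3, C6 epimers in equilibrium | CCCCCCCCCCCCCCCCC1(O)C=C[C@H](CC(=O)OC)OO1 | intermediate
15 | methyl 2-(6-hexadecyl-6-methoxy-3,6-dihydro-1,2-dioxin-3-yl)acetate, racemic, pair of C6 epimers | CCCCCCCCCCCCCCCCC1(OC)C=C[C@H](CC(=O)OC)OO1 | intermediate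
16 | methyl 2-[(3S*,6R*)-6-hexadecyl-6-methoxy-3,6-dihydro-1,2-dioxin-3-yl]acetate, racemic, methoxy trans to the arm | CCCCCCCCCCCCCCCC[C@]1(OC)C=C[C@H](CC(=O)OC)OO1 | intermediate
17 | methyl 2-[(3S,6R)-6-hexadecyl-6-methoxy-3,6-dihydro-1,2-dioxin-3-yl]acetate | CCCCCCCCCCCCCCCC[C@]1(OC)C=C[C@H](CC(=O)OC)OO1 | target

Total step count: 9. Longest linear sequence: 9 steps (1 to 17); 7 enters at step 3.

Steps most likely to fail

Step 6 (the proposed new method). The acylallyl radical may lose its cis geometry, or release dioxygen again, before the peroxyl radical is reduced, which leaves a trans hydroperoxide that cannot close. The cyclobutenol may also undergo conrotatory electrocyclic opening, thermally or through its metal alkoxide, before the radical path starts (12 should be kept at or below 20 °C and away from base), and cobalt may fragment the peroxide ring once it is formed. The fallback uses known chemistry, sets out from 12 and comes back to the route at 14. Warming 12 in toluene at 80 °C should open the ring to the dienol, and a trace of Et3N should bring the derived ketone into conjugation as methyl (4E)-6-oxodocos-4-enoate F1. Dye-sensitised photooxygenation of F1 (O2, tetraphenylporphyrin, broadband light through Pyrex, CH2Cl2, 0 °C) should photoenolise it through the cis enone to the cis dienol, which adds singlet oxygen across C3 and C6 in a [4+2] manner and gives 14.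

Step 5. The strained epoxide may rearrange by ring contraction faster than the selenolate opens it, the syn-elimination may be slow inside the four-membered ring, or the new alkene may be over-oxidised. The fallback avoids the epoxide, sets out from 9 and comes back to the route at 12. OsO4 (cat.) with N-methylmorpholine N-oxide should add anti to the arm and give methyl 2-(2-hexadecyl-2,3-dihydroxycyclobutyl)acetate F2. Swern oxidation of the secondary hydroxyl should then give methyl 2-(2-hexadecyl-2-hydroxy-3-oxocyclobutyl)acetate F3, and TMSCl with imidazole should give methyl 2-[2-hexadecyl-3-oxo-2-(trimethylsilyloxy)cyclobutyl]acetate F4. KN(SiMe3)2 and PhNTf2 should convert the ketone, whose only enolisable position is the ring methylene, into methyl 2-[4-hexadecyl-3-(trifluoromethanesulfonyloxy)-4-(trimethylsilyloxy)cyclobut-2-en-1-yl]acetate F5. Pd(PPh3)4, Bu3SnH and LiCl in THF at 25 °C should reduce the triflate to methyl 2-[4-hexadecyl-4-(trimethylsilyloxy)cyclobut-2-en-1-yl]acetate F6, and citric acid in methanol at 0 °C should remove the silyl group to give 12.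

Step 3. The strained enol triflate may be reduced or homocoupled, or the Grignard reagent may attack the ester instead of coupling. The fallback sets out from 6, replaces the basic Grignard reagent by a neutral organoborane and comes back to the route at 9. Hydroboration of 1-hexadecene with 9-BBN-H should give 9-hexadecyl-9-borabicyclo[3.3.1]nonane F7, and B-alkyl Suzuki–Miyaura coupling of F7 with 6 (PdCl2(dppf), K3PO4, THF/DMF/H2O, 25–40 °C) should give 9.

Further compounds
F1 | step 6 | methyl (4E)-6-oxodocos-4-enoate | CCCCCCCCCCCCCCCCC(=O)/C=C/CCC(=O)OC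
F2 | step 5 | methyl 2-(2-hexadecyl-2,3-dihydroxycyclobutyl)acetate, racemic, both hydroxyls trans to the arm | COC(=O)C[C@@H]1C[C@@H](O)[C@]1(O)CCCCCCCCCCCCCCCC
F3 | step 5 | methyl 2-(2-hexadecyl-2-hydroxy-3-oxocyclobutyl)acetate, racemic, hydroxyl trans to the arm | COC(=O)C[C@@H]1CC(=O)[C@]1(O)CCCCCCCCCCCCCCCC
F4 | step 5 | methyl 2-[2-hexadecyl-3-oxo-2-(trimethylsilyloxy)cyclobutyl]acetate, racemic | COC(=O)C[C@@H]1CC(=O)[C@]1(O[Si](C)(C)C)CCCCCCCCCCCCCCCC
F5 | step 5 | methyl 2-[4-hexadecyl-3-(trifluoromethanesulfonyloxy)-4-(trimethylsilyloxy)cyclobut-2-en-1-yl]acetate, racemic | COC(=O)C[C@@H]1C=C(OS(=O)(=O)C(F)(F)F)[C@]1(O[Si](C)(C)C)CCCCCCCCCCCCCCCC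
F6 | step 5 | methyl 2-[4-hexadecyl-4-(trimethylsilyloxy)cyclobut-2-en-1-yl]acetate, racemic, silyloxy trans to the arm | COC(=O)C[C@@H]1C=C[C@]1(O[Si](C)(C)C)CCCCCCCCCCCCCCCC
F7 | step 3 | 9-hexadecyl-9-borabicyclo[3.3.1]nonane | CCCCCCCCCCCCCCCCB1C2CCCC1CCC2
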